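**Plan**

- Retrosynthesis: the O1–C2 bond of ring C is cut first (retro-oxa-Michael) to a 2'-hydroxychalcone, and the two methyl ethers on O5 and O7 are removed. The ring A bond C4a–C5 is then cut (retro-Claisen; it is the same as C4a–C8a while ring A is still symmetric), and last the chain bond C4–C4a between a diketo ester trianion and a cinnamoyl Weinreb amide.
- Enabling feature: ring A carries oxygen on C5, C7 and C8a in a 1,3,5 pattern and bears the C4 carbonyl on C4a, between C5 and C8a. It is an acylphloroglucinol whose six carbons and three oxygens are three acetate units of a chain begun by the 3,4,5-trimethoxycinnamoyl group.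
- Forward order: the chain is joined at C4–C4a, ring A is closed by Claisen condensation and aromatises, O5 and O7 are methylated while the chelated hydroxyl stays free, and ring C is closed last.
- Stereochemistry: C2 (S) is the only stereocentre and is set in the final ring closure by a cinchona-derived thiourea catalyst; the E alkene comes from the cinnamic acid.

Key step: step 4

Assumption: the pseudo-enantiomer of the thiourea that delivers the (S)-flavanone is fixed in a first screen, and the route is written for it (polycarbonyl compounds are drawn as keto tautomers).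

**Route**

Step 1
Reactants: 1 dehydroacetic acid (3-acetyl-6-methyl-2H-pyran-2,4(3H)-dione)
Product: 2 methyl 3,5-dioxohexanoate
Conditions: Mg(OMe)2 (2 equiv, commercial solution in MeOH), MeOH, reflux; then cold 1 M HCl
Reagents that add atoms: magnesium methoxide (supplies the ester OCH3), [Mg+2].[O-]C.[O-]C; methanol, CO
Why: Methoxide opens the pyranone lactone and removes the 3-acetyl group by retro-Claisen cleavage, and the magnesium chelate of the resulting 3,5-diketo ester resists re-lactonisation, a known preparation of this ester.

Step 2
Reactants: 3 (E)-3,4,5-trimethoxycinnamic acid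
Product: 5 (E)-N-methoxy-N-methyl-3-(3,4,5-trimethoxyphenyl)prop-2-enamide, via (E)-3,4,5-trimethoxycinnamoyl imidazolide 4 (not isolated)
Conditions: CDI (1.2 equiv), CH2Cl2, 25 °C; then MeNH(OMe)·HCl (1.5 equiv), 25 °C
Reagents that add atoms: 1,1'-carbonyldiimidazole, O=C(n1ccnc1)n1ccnc1 (imidazolyl group of 4 only); N,O-dimethylhydroxylamine hydrochloride, CNOC.Cl
Why: Standard Weinreb amide formation by carbonyldiimidazole activation and aminolysis of the acyl imidazolide, which leaves the E alkene and the aryl ethers untouched.

Step 3
Reactants: 2 methyl 3,5-dioxohexanoate (2 equiv); 5 (E)-N-methoxy-N-methyl-3-(3,4,5-trimethoxyphenyl)prop-2-enamide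
Product: 7 methyl (E)-3,5,7-trioxo-9-(3,4,5-trimethoxyphenyl)non-8-enoate, via trilithium trianion of methyl 3,5-dioxohexanoate 6 (not isolated)
Conditions: LiN(i-Pr)2 (3.1 equiv per 2), THF, −78 → 0 °C; then 5 (0.5 equiv per 2), −78 → −20 °C; cold dilute HCl to pH 4, rapid extraction, used crude (excess 2 is carried along and washed out after step 4)
Reagents that add atoms: lithium diisopropylamide, [Li+].CC(C)[N-]C(C)C (lithium of 6 only)
Why: Claisen-type acylation of a β-polycarbonyl polyanion, in which the trianion reacts at C6, its last-formed and most nucleophilic carbanion, and the Weinreb amide takes the nucleophile at the carbonyl carbon without conjugate addition or over-addition.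

Step 4
Reactants: 7 methyl (E)-3,5,7-trioxo-9-(3,4,5-trimethoxyphenyl)non-8-enoate
Product: 8 (E)-1-(2,4,6-trihydroxyphenyl)-3-(3,4,5-trimethoxyphenyl)prop-2-en-1-one (2',4',6'-trihydroxy-3,4,5-trimethoxychalcone)
Conditions: Mg(OMe)2 (4 equiv), dry MeOH, Ar, 25 → 50 °C; then ice-cold 1 M HCl, rapid extraction
Reagents that add atoms: none
Why: Magnesium methoxide turns 7 into a chelated polyenolate in which the C6 carbanion, flanked by the C5 and C7 carbonyls, attacks the magnesium-activated ester carbon C1; loss of methoxide and threefold enolisation give the aromatic phloroglucinol ring with the cinnamoyl group on the new ring carbon. The closest known reaction type is the intramolecular Claisen (Dieckmann-type) cyclisation of 3,5,7-triketo esters and of the related 6-acylmethyl-4-hydroxy-2-pyranones to acylphloroglucinols under magnesium methoxide. Ring A closes in the 6-exo-trig mode, the ester C=O lying outside the new ring. No stereocentre is formed and the E alkene is a spectator. The step needs the Claisen mode (C6 to C1) to beat the aldol mode (C2 to C7) that would give a resorcylate, and to beat O-cyclisation to pyranones. The C7 carbonyl is a conjugated cinnamoyl ketone held as an enolate in the chelate and is therefore a poor electrophile, while the ester is the one carbonyl not tied up as an enolate, and the water-free medium prevents hydrolysis to the acid, which would follow the aldol path.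

Step 5
Reactants: 8 (E)-1-(2,4,6-trihydroxyphenyl)-3-(3,4,5-trimethoxyphenyl)prop-2-en-1-one
Product: 9 (E)-1-(2-hydroxy-4,6-dimethoxyphenyl)-3-(3,4,5-trimethoxyphenyl)prop-2-en-1-one
Conditions: Me2SO4 (2.2 equiv), K2CO3 (3 equiv), acetone, reflux
Reagents that add atoms: dimethyl sulfate, COS(=O)(=O)OC
Why: Williamson ether synthesis in which the 4'-hydroxyl and one of the two equivalent ortho hydroxyls are methylated while the last ortho hydroxyl is protected by its hydrogen bond to the carbonyl, and any flavanone formed from 8 under base should reopen by β-elimination under the same conditions and converge on 9.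

Step 6
Reactants: 9 (E)-1-(2-hydroxy-4,6-dimethoxyphenyl)-3-(3,4,5-trimethoxyphenyl)prop-2-en-1-one
Product: 10 (2S)-5,7-dimethoxy-2-(3,4,5-trimethoxyphenyl)chroman-4-one
Conditions: N-[3,5-bis(trifluoromethyl)phenyl]-N'-(6'-methoxycinchonan-9-yl)thiourea (9-epi, quinine- or quinidine-derived, 10 mol %; pseudo-enantiomer chosen for the 2S configuration), toluene, 0–25 °C
Reagents that add atoms: none
Why: Catalytic asymmetric intramolecular oxa-Michael addition (6-endo-trig) of a 2'-hydroxychalcone, in which the quinuclidine nitrogen deprotonates the phenol while the thiourea hydrogen-bonds the enone carbonyl, so the phenoxide is delivered within a chiral ion pair to one face of the β-carbon and C2 is set as S under catalyst control, the 6'-methoxy group shifting the chalcone–flavanone balance toward the closed ring.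

**Compound list**

1 | dehydroacetic acid (3-acetyl-6-methyl-2H-pyran-2,4(3H)-dione) | CC(=O)C1C(=O)C=C(C)OC1=O | starting material
2 | methyl 3,5-dioxohexanoate | COC(=O)CC(=O)CC(C)=O | intermediate
3 | (E)-3,4,5-trimethoxycinnamic acid | COc1cc(/C=C/C(=O)O)cc(OC)c1OC | starting material
4 | (E)-1-(imidazol-1-yl)-3-(3,4,5-trimethoxyphenyl)prop-2-en-1-one (cinnamoyl imidazolide) | COc1cc(/C=C/C(=O)n2ccnc2)cc(OC)c1OC | intermediate (not isolated)
5 | (E)-N-methoxy-N-methyl-3-(3,4,5-trimethoxyphenyl)prop-2-enamide | COc1cc(/C=C/C(=O)N(C)OC)cc(OC)c1OC | intermediate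
6 | trilithium trianion of methyl 3,5-dioxohexanoate (tris-enolate) | [Li+].[Li+].[Li+].C=C([O-])C=C([O-])C=C([O-])OC | intermediate (not isolated)
7 | methyl (E)-3,5,7-trioxo-9-(3,4,5-trimethoxyphenyl)non-8-enoate | COC(=O)CC(=O)CC(=O)CC(=O)/C=C/c1cc(OC)c(OC)c(OC)c1 | intermediate
8 | (E)-1-(2,4,6-trihydroxyphenyl)-3-(3,4,5-trimethoxyphenyl)prop-2-en-1-one | O=C(/C=C/c1cc(OC)c(OC)c(OC)c1)c1c(O)cc(O)cc1O | intermediate
9 | (E)-1-(2-hydroxy-4,6-dimethoxyphenyl)-3-(3,4,5-trimethoxyphenyl)prop-2-en-1-one | COc1cc(O)c(C(=O)/C=C/c2cc(OC)c(OC)c(OC)c2)c(OC)c1 | intermediate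
10 | (2S)-5,7-dimethoxy-2-(3,4,5-trimethoxyphenyl)chroman-4-one | COc1cc(OC)c2c(c1)O[C@H](c1cc(OC)c(OC)c(OC)c1)CC2=O | target

**Step count**

Total: 6 steps. Longest linear sequence: 5 steps (from 1 through steps 1, 3, 4, 5, 6; equally from 3 through steps 2, 3, 4, 5, 6).

**Steps most likely to fail**

Step 4. The open-chain triketo ester may close in the wrong mode (aldol closure from C2 onto C7, or O-cyclisation to a pyranone), or methoxide may add to the enone before the ring forms. The fallback gives up the ring construction and acylates a preformed ring A. It sets out from 3, which oxalyl chloride and catalytic DMF in CH2Cl2 convert to (E)-3-(3,4,5-trimethoxyphenyl)prop-2-enoyl chloride F1. Friedel–Crafts acylation of commercial 1,3,5-trimethoxybenzene with F1 (AlCl3, CH2Cl2, 0 °C) should give (E)-1-(2,4,6-trimethoxyphenyl)-3-(3,4,5-trimethoxyphenyl)prop-2-en-1-one F2. BCl3 (1.1 equiv, CH2Cl2, −78 → 0 °C) should then cleave only the methyl ether ortho to the carbonyl, through the boron chelate, and the fallback comes back to the route at 9.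

Step 6. The ring closure is reversible, so facial selectivity may be poor, the enantiomeric purity may erode by ring opening and reclosure, and conversion may stall at the chalcone–flavanone equilibrium. The fallback separates ring closure from stereocontrol and sets out from 9. NaOAc in refluxing EtOH should close 9 to racemic 5,7-dimethoxy-2-(3,4,5-trimethoxyphenyl)chroman-4-one F3. Asymmetric transfer hydrogenation of F3 as a kinetic resolution (RuCl[(R,R)-TsDPEN](p-cymene), HCO2H/Et3N, EtOAc, to about half conversion) is expected to reduce the (2R) enantiomer to the cis alcohol (2R,4R)-5,7-dimethoxy-2-(3,4,5-trimethoxyphenyl)chroman-4-ol F4. The (2S) ketone should remain and is separated by chromatography, so the fallback comes back to the route at 10.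

Step 3. Proton transfer from the acidic product to unreacted trianion may stall the acylation, the trianion may add in conjugate fashion to the cinnamoyl unit, and the open-chain ester may cyclise during the acidic work-up. The fallback carries the chain as its stable lactone and sets out from 5. Commercial 4-hydroxy-6-methyl-2H-pyran-2-one is doubly deprotonated with LiN(i-Pr)2 (2.2 equiv, THF, −78 °C) and acylated at the 6-methyl carbon with 5, which should give 4-hydroxy-6-[(E)-2-oxo-4-(3,4,5-trimethoxyphenyl)but-3-en-1-yl]-2H-pyran-2-one F5. Heating F5 with Mg(OMe)2 in MeOH should open the lactone to the magnesium chelate of 7 and close it in the Claisen mode in the same flask, so the fallback comes back to the route at 8.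

**Further compounds**

F1 | step 4 | (E)-3-(3,4,5-trimethoxyphenyl)prop-2-enoyl chloride | COc1cc(/C=C/C(=O)Cl)cc(OC)c1OC
F2 | step 4 | (E)-1-(2,4,6-trimethoxyphenyl)-3-(3,4,5-trimethoxyphenyl)prop-2-en-1-one | COc1cc(OC)c(C(=O)/C=C/c2cc(OC)c(OC)c(OC)c2)c(OC)c1
F3 | step 6 | rac-5,7-dimethoxy-2-(3,4,5-trimethoxyphenyl)chroman-4-one | COc1cc(OC)c2c(c1)OC(c1cc(OC)c(OC)c(OC)c1)CC2=O
F4 | step 6 | (2R,4R)-5,7-dimethoxy-2-(3,4,5-trimethoxyphenyl)chroman-4-ol | COc1cc(OC)c2c(c1)O[C@@H](c1cc(OC)c(OC)c(OC)c1)C[C@H]2O
F5 | step 3 | 4-hydroxy-6-[(E)-2-oxo-4-(3,4,5-trimethoxyphenyl)but-3-en-1-yl]-2H-pyran-2-one | O=C1C=C(O)C=C(CC(=O)/C=C/c2cc(OC)c(OC)c(OC)c2)O1
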